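The chemist deciding the next charge is you, and the choice is whether to leave the reagent at its full feed or cut it.

| setting | teal | flask |
|---|---|---|
| left-handed substrate | 0.050 M | 0.050 M |
| right-handed substrate | 0.050 M | 0.050 M |
| reagent | 0.125 M (fed, over 6.0 h) | 0.125 M (fed, over 6.0 h) |
| free catalyst | 29 µM | 29 µM |
| racemization catalyst | 80 µM | 80 µM |
| added ligand | 0.46 mM | 0.46 mM |
| remark | the very flask that is asked about, followed so far |  |
| time |  | 8.0 h |

- teal (time / h: left-handed product / %, right-handed product / %): 0.667: 5, 2; 1.33: 14, 6; 2.00: 23, 10; 2.50: 28, 11

(readings scatter by 2 percentage points)

- free catalyst is single-handed; left-handed substrate and right-handed substrate are mirror images of each other, charged as a racemate, each of them at the stated concentration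
- the numbers in the tables scatter with a standard deviation of 2 percentage points
- an excess is below zero if the other one leads

- left-handed product and right-handed product together, in percent of the left-handed substrate and right-handed substrate charged together, at 8.0 h
- excess of left-handed product over right-handed product in the product at 8.0 h
- whether the exchange between left-handed substrate and right-handed substrate keeps pace with the reaction: how far the product's excess at 8.0 h gets from its value without exchange to its value with instant exchange (above 80% keeps pace, below 20% hardly takes part, else lags behind)

Read the teal run, which is this flask followed so far, as a ratio. Summed over its four readings, left-handed product over right-handed product gives a cumulative ratio of 2.41, a reading with a scatter of 2 percentage points on each value, and so a mean excess of 41.4% over that stretch of the run.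

A racemic charge is left-handed in half of its substrate, and without exchange left-handed product cannot pass that. Define the break yield as the total yield at which left-handed product, in product holding that mean excess, equals the left-handed charge: 70.7%. It is a ceiling of mass: below it, the left-handed charge has room for that excess. Above it, holding that excess takes right-handed substrate crossing over, and the demand, as a fraction of the charge, is half of yield over break yield, less one half.

The teal run stops at a yield of 39.0%, below the break yield, so the ceiling of mass shows no crossing in it. The full feed supplies 125% of the substrate, more than the break yield, so I would leave the charge: this run tests it. At a yield of 95%, my two ends are an excess of at most 5.26% with no crossing, and 41.4% with a demand of 17.2% met. The readings do not place the flask between those ends, so I name no point.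

The forecast does: a yield of 95% (78% to 100%), an excess of 30% (15% to 41%), and an exchange that lags behind, since “Exchange therefore clearly operates”. That excess asks for a crossing of 11.8%.

The flask gives a yield of 95.0% and an excess of 10.1%, and the exchange hardly takes part, at 9.8% of the way.

    reagent + racemization catalyst → spent catalyst (k = 0.00120 M⁻¹ s⁻¹)
    left-handed substrate + racemization catalyst ⇌ right-handed substrate + racemization catalyst, rate k2*[racemization catalyst]*[left-handed substrate] forward; the back reaction follows from the equilibrium constant (k = 0.120 M⁻¹ s⁻¹)
    racemization catalyst + added ligand ⇌ idle complex, settled at all times (K = 160 M⁻¹)
    reagent + free catalyst + right-handed substrate → free catalyst + right-handed product (k = 130 M⁻² s⁻¹)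
    reagent + free catalyst + left-handed substrate → free catalyst + left-handed product (k = 420 M⁻² s⁻¹)

In this flask, left-handed product reaches 52.3% with 0.130% of left-handed substrate beside it, so the net crossing is 2.47%, less than the 17.2% demanded at this yield. The neighbour flask, charged with 0.031 M of reagent, enough for 31.0% of the substrate, stops at a yield of 30.9%, below the break yield, where the ceiling of mass calls for no crossing. Its excess is 46.4%.

All runs were computed on assumed constants; scatter was added.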